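Ring A of the flavone is cut as a folded tetraketide: C8, the carbon that bears ring D, is the methylene flanked by the C7 and C8a carbonyls. An arylacetate therefore supplies ring D, C8 and C8a, and 4-methoxy-6-methyl-2-pyranone supplies C7, C6, C5, C4a, C4 and C3, the C5 oxygen being carried as a methyl enol ether. In one operation the key step forms C7–C8 (enolate acylation by the lactone carbonyl) and C4a–C8a (Claisen closure) and aromatises ring A as an acetophenone whose only hydroxyl next to the acetyl group is C8a-OH. The precursor is a mixed homophthalate: methyl arylacetate ester, tert-butyl benzoate ester, two methyl ethers.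

Key step: step 5

Assumption: the target is drawn without axial configuration, so the hindered bond between C8 and ring D is formed without control (racemic about the axis if rotation is slow).

Step 1
Reactants: 1 2-bromo-3,4-dimethoxybenzaldehyde
Product: 2 2-bromo-3,4-dimethoxybenzoic acid
Conditions: NaClO2, NaH2PO4, 2-methyl-2-butene, t-BuOH/H2O, rt
Reagents that add atoms: sodium chlorite, [Na+].[O-]Cl=O
Why: Pinnick oxidation takes the aldehyde to the acid through its chlorous acid adduct, the alkene scavenging hypochlorous acid so that the electron-rich ring is not chlorinated.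

Step 2
Reactants: 2 2-bromo-3,4-dimethoxybenzoic acid; 3 dimethyl malonate
Product: 4 2-(1,3-dimethoxy-1,3-dioxopropan-2-yl)-3,4-dimethoxybenzoic acid
Conditions: NaH (3 equiv), CuBr (10 mol %), neat 3 (excess), 75 °C; aq. HCl
Reagents that add atoms: none
Why: Hurtley reaction, in which the ortho carboxylate binds copper and delivers it to the neighbouring C–Br bond, so that sodium malonate should displace bromide even though the position is also flanked by a methoxy group.

Step 3
Reactants: 4 2-(1,3-dimethoxy-1,3-dioxopropan-2-yl)-3,4-dimethoxybenzoic acid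
Product: 5 tert-butyl 2-(1,3-dimethoxy-1,3-dioxopropan-2-yl)-3,4-dimethoxybenzoate
Conditions: Cl3CC(=NH)Ot-Bu (2 equiv), CH2Cl2/cyclohexane, rt
Reagents that add atoms: tert-butyl 2,2,2-trichloroacetimidate, CC(C)(C)OC(=N)C(Cl)(Cl)Cl
Why: Imidate esterification, in which the carboxylic acid protonates the imidate and captures the tert-butyl cation under neutral conditions that leave the malonate C–H and the methyl esters untouched.

Step 4
Reactants: 5 tert-butyl 2-(1,3-dimethoxy-1,3-dioxopropan-2-yl)-3,4-dimethoxybenzoate
Product: 6 tert-butyl 3,4-dimethoxy-2-(2-methoxy-2-oxoethyl)benzoate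
Conditions: LiCl (2 equiv), H2O (2 equiv), DMSO, 130 °C
Reagents that add atoms: none
Why: Krapcho dealkoxycarbonylation, in which chloride demethylates one malonate ester by SN2, the carboxylate loses CO2 to a benzylic ester enolate that water protonates, and the hindered tert-butyl benzoate is inert to chloride.

Step 5
Reactants: 6 tert-butyl 3,4-dimethoxy-2-(2-methoxy-2-oxoethyl)benzoate; 7 4-methoxy-6-methyl-2H-pyran-2-one
Product: 9 tert-butyl 2-(3-acetyl-2,6-dihydroxy-4-methoxyphenyl)-3,4-dimethoxybenzoate, via ring-opened keto ester 8 (not isolated)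
Conditions: LiN(SiMe3)2 (1.1 equiv), THF, −78 °C; 7 (1.2 equiv), −78 to 0 °C; then Mg(OMe)2 (4 equiv), MeOH, 65 °C; aq. HCl
Reagents that add atoms: none
Why: Proposed new method: the lithium enolate of 6 should be C-acylated by the lactone carbonyl of 7 (bond C7–C8), the tetrahedral adduct collapsing with expulsion of the ring oxygen as a vinylogous diketonate to give chain 8, in which the C4 ketone is set free and the C5 oxygen remains a methyl enol ether; Mg(OMe)2 then chelates the β-keto ester, generates the C4/C4a enolate and lets C4a add to the methyl ester carbonyl (bond C4a–C8a) with loss of methoxide, after which enolisation aromatises ring A. The closest known reaction types are the base-mediated Claisen cyclisation of 3,5,7-trioxoalkanoates to acylphloroglucinols and the ring opening of 2-pyranones by carbon nucleophiles. Ring A closes by a 6-exo-trig acyl substitution of the Dieckmann type. No stereocentre is created, since the C8 centre of 8 is lost on aromatisation and the biaryl axis that emerges is not controlled. The step needs C-acylation at the lactone carbonyl followed by Claisen closure from C4a, not aldol closure or attack on the ring-D ester: the aryl group on C8 prevents any aldol adduct through C8 from dehydrating to an arene and so keeps it reversible, the tert-butyl benzoate is too hindered to accept an acyl transfer so that the methyl ester is the only acceptor, and the enol ether blocks C5 as an electrophile. Because C5 stays methylated, the C8a hydroxyl is the only free oxygen next to the acetyl group, which fixes the later pyranone closure to the 8-aryl pattern.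

Step 6
Reactants: 9 tert-butyl 2-(3-acetyl-2,6-dihydroxy-4-methoxyphenyl)-3,4-dimethoxybenzoate
Product: 10 tert-butyl 2-(3-acetyl-2-hydroxy-4,6-dimethoxyphenyl)-3,4-dimethoxybenzoate
Conditions: MeI (1.1 equiv), K2CO3, acetone, 50 °C
Reagents that add atoms: iodomethane, CI
Why: Williamson etherification selective for the C7 hydroxyl, which is free and the more acidic one, whereas the C8a hydroxyl is tied up in a hydrogen bond to the acetyl carbonyl; capping C7-OH removes the phenoxide that would slow the following condensation.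

Step 7
Reactants: 10 tert-butyl 2-(3-acetyl-2-hydroxy-4,6-dimethoxyphenyl)-3,4-dimethoxybenzoate; 11 3,4-dimethoxybenzaldehyde
Product: 12 tert-butyl 2-{3-[(2E)-3-(3,4-dimethoxyphenyl)prop-2-enoyl]-2-hydroxy-4,6-dimethoxyphenyl}-3,4-dimethoxybenzoate
Conditions: KOH (50% aq.), EtOH, rt; aq. HCl
Reagents that add atoms: none
Why: Claisen–Schmidt condensation, in which the methyl ketone enolate adds to the non-enolisable aldehyde and E1cB loss of water gives the E-enone under thermodynamic control, the tert-butyl ester resisting hydroxide at room temperature.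

Step 8
Reactants: 12 tert-butyl 2-{3-[(2E)-3-(3,4-dimethoxyphenyl)prop-2-enoyl]-2-hydroxy-4,6-dimethoxyphenyl}-3,4-dimethoxybenzoate
Product: 14 tert-butyl 2-[2-(3,4-dimethoxyphenyl)-5,7-dimethoxy-4-oxo-4H-chromen-8-yl]-3,4-dimethoxybenzoate, via flavanone 13 (not isolated)
Conditions: I2 (10 mol %), DMSO, 120 °C
Reagents that add atoms: none
Why: Iodine-catalysed oxidative cyclisation of a 2'-hydroxychalcone, in which 6-endo-trig oxa-Michael closure through the C8a hydroxyl gives the flavanone, α-iodination and loss of HI give the flavone, and DMSO reoxidises HI to I2.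

Step 9
Reactants: 14 tert-butyl 2-[2-(3,4-dimethoxyphenyl)-5,7-dimethoxy-4-oxo-4H-chromen-8-yl]-3,4-dimethoxybenzoate
Product: 15 2-[2-(3,4-dihydroxyphenyl)-5,7-dihydroxy-4-oxo-4H-chromen-8-yl]-3,4-dihydroxybenzoic acid
Conditions: BBr3 (12 equiv), CH2Cl2, −78 °C to rt; ice/H2O
Reagents that add atoms: none
Why: Lewis-acid ether cleavage, in which BBr3 complexes each methoxy oxygen and bromide removes the six methyl groups, the tert-butyl ester ionises to the acid under the same conditions, and hydrolysis of the borates on work-up frees the phenols.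

Compound list
1 | 2-bromo-3,4-dimethoxybenzaldehyde | COc1ccc(C=O)c(Br)c1OC | starting material
2 | 2-bromo-3,4-dimethoxybenzoic acid | COc1ccc(C(=O)O)c(Br)c1OC | intermediate
3 | dimethyl malonate | COC(=O)CC(=O)OC | starting material
4 | 2-(1,3-dimethoxy-1,3-dioxopropan-2-yl)-3,4-dimethoxybenzoic acid | COC(=O)C(C(=O)OC)c1c(OC)c(OC)ccc1C(=O)O | intermediate
5 | tert-butyl 2-(1,3-dimethoxy-1,3-dioxopropan-2-yl)-3,4-dimethoxybenzoate | COC(=O)C(C(=O)OC)c1c(OC)c(OC)ccc1C(=O)OC(C)(C)C | intermediate
6 | tert-butyl 3,4-dimethoxy-2-(2-methoxy-2-oxoethyl)benzoate | COC(=O)Cc1c(OC)c(OC)ccc1C(=O)OC(C)(C)C | intermediate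
7 | 4-methoxy-6-methyl-2H-pyran-2-one | COc1cc(C)oc(=O)c1 | starting material
8 | tert-butyl 2-[(4E)-1,5-dimethoxy-1,3,7-trioxooct-4-en-2-yl]-3,4-dimethoxybenzoate (racemic at C2 of the chain, present as its enolate, not isolated) | COC(=O)C(c1c(OC)c(OC)ccc1C(=O)OC(C)(C)C)C(=O)/C=C(/OC)CC(C)=O | intermediate
9 | tert-butyl 2-(3-acetyl-2,6-dihydroxy-4-methoxyphenyl)-3,4-dimethoxybenzoate | CC(=O)c1c(OC)cc(O)c(-c2c(OC)c(OC)ccc2C(=O)OC(C)(C)C)c1O | intermediate
10 | tert-butyl 2-(3-acetyl-2-hydroxy-4,6-dimethoxyphenyl)-3,4-dimethoxybenzoate | CC(=O)c1c(OC)cc(OC)c(-c2c(OC)c(OC)ccc2C(=O)OC(C)(C)C)c1O | intermediate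
11 | 3,4-dimethoxybenzaldehyde | COc1ccc(C=O)cc1OC | starting material
12 | tert-butyl 2-{3-[(2E)-3-(3,4-dimethoxyphenyl)prop-2-enoyl]-2-hydroxy-4,6-dimethoxyphenyl}-3,4-dimethoxybenzoate | COc1ccc(/C=C/C(=O)c2c(OC)cc(OC)c(-c3c(OC)c(OC)ccc3C(=O)OC(C)(C)C)c2O)cc1OC | intermediate
13 | tert-butyl 2-[2-(3,4-dimethoxyphenyl)-5,7-dimethoxy-4-oxo-3,4-dihydro-2H-chromen-8-yl]-3,4-dimethoxybenzoate (racemic at C2, not isolated) | COc1ccc(C2CC(=O)c3c(OC)cc(OC)c(-c4c(OC)c(OC)ccc4C(=O)OC(C)(C)C)c3O2)cc1OC | intermediate
14 | tert-butyl 2-[2-(3,4-dimethoxyphenyl)-5,7-dimethoxy-4-oxo-4H-chromen-8-yl]-3,4-dimethoxybenzoate | COc1ccc(-c2cc(=O)c3c(OC)cc(OC)c(-c4c(OC)c(OC)ccc4C(=O)OC(C)(C)C)c3o2)cc1OC | intermediate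
15 | 2-[2-(3,4-dihydroxyphenyl)-5,7-dihydroxy-4-oxo-4H-chromen-8-yl]-3,4-dihydroxybenzoic acid | O=C(O)c1ccc(O)c(O)c1-c1c(O)cc(O)c2c(=O)cc(-c3ccc(O)c(O)c3)oc12 | target

Total step count: 9. Longest linear sequence: 9 steps (1 to 15); 3, 7 and 11 are purchased and enter at steps 2, 5 and 7.

Steps most likely to fail

1. Step 5 (the proposed new method). What may go wrong:
- proton transfer from the acidic 6-methyl group of 7 to the ester enolate in place of C-acylation;
- conjugate attack at C6 of the pyranone;
- methanolysis of the ring-opened chain by retro-Claisen cleavage before ring closure;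
- ring closure in a mode other than C4a to C8a.

Fallback by known chemistry, setting out from 1 and coming back at 15: the bond between C8 and ring D is made by cross-coupling on a preformed flavone. Commercial 2-(3,4-dimethoxyphenyl)-5,7-dimethoxy-4H-chromen-4-one (COc1ccc(-c2cc(=O)c3c(OC)cc(OC)cc3o2)cc1OC) is iodinated with I2 and CF3CO2Ag in CH2Cl2. Electrophilic substitution of 5,7-dimethoxyflavones is directed to C8, so this should give 2-(3,4-dimethoxyphenyl)-8-iodo-5,7-dimethoxy-4H-chromen-4-one F1. Miyaura borylation (B2pin2, PdCl2(dppf), KOAc, dioxane, 90 °C) should give 2-(3,4-dimethoxyphenyl)-5,7-dimethoxy-8-(4,4,5,5-tetramethyl-1,3,2-dioxaborolan-2-yl)-4H-chromen-4-one F2. Suzuki–Miyaura coupling of F2 with bromide 1 (Pd(OAc)2, SPhos, K3PO4, toluene/H2O, 100 °C) should give 2-[2-(3,4-dimethoxyphenyl)-5,7-dimethoxy-4-oxo-4H-chromen-8-yl]-3,4-dimethoxybenzaldehyde F3. Pinnick oxidation as in step 1 should give 2-[2-(3,4-dimethoxyphenyl)-5,7-dimethoxy-4-oxo-4H-chromen-8-yl]-3,4-dimethoxybenzoic acid F4, and BBr3 under the conditions of step 9 should give 15.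

2. Step 9. What may go wrong: acid-promoted ring closure of the ring-D carboxyl onto the newly freed C7 hydroxyl during deprotection or work-up, and incomplete cleavage of the hindered ethers.

Fallback, setting out from 14 and coming back at 15: the ring closure is accepted and then reversed. After treatment of 14 with BBr3 the crude material is heated in AcOH to convert everything into the lactone formed between the ring-D carboxyl and the C7 oxygen (a dibenzo-α-pyranone fused to the chromone) F5, which is purified. Saponification with degassed aq. NaOH containing Na2S2O4 under argon at rt opens the lactone. Acidification to pH 3 at 0 °C with immediate isolation should give 15.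

3. Step 2. What may go wrong: slow substitution at a C–Br bond flanked by two ortho groups, with competing reduction of the C–Br bond.

Fallback, setting out from 2 and coming back at 5: the ester is made first and the metal is changed. Acid 2 with tert-butyl 2,2,2-trichloroacetimidate (CH2Cl2/cyclohexane, rt) should give tert-butyl 2-bromo-3,4-dimethoxybenzoate F6. Palladium-catalysed α-arylation of malonate 3 (Pd(dba)2, P(t-Bu)3, K3PO4, toluene, 80 °C) proceeds by oxidative addition to zerovalent palladium and reductive elimination from an arylpalladium enolate, and should give 5.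

Further compounds
F1 | step 5 | 2-(3,4-dimethoxyphenyl)-8-iodo-5,7-dimethoxy-4H-chromen-4-one | COc1ccc(-c2cc(=O)c3c(OC)cc(OC)c(I)c3o2)cc1OC
F2 | step 5 | 2-(3,4-dimethoxyphenyl)-5,7-dimethoxy-8-(4,4,5,5-tetramethyl-1,3,2-dioxaborolan-2-yl)-4H-chromen-4-one | COc1ccc(-c2cc(=O)c3c(OC)cc(OC)c(B4OC(C)(C)C(C)(C)O4)c3o2)cc1OC
F3 | step 5 | 2-[2-(3,4-dimethoxyphenyl)-5,7-dimethoxy-4-oxo-4H-chromen-8-yl]-3,4-dimethoxybenzaldehyde | COc1ccc(-c2cc(=O)c3c(OC)cc(OC)c(-c4c(OC)c(OC)ccc4C=O)c3o2)cc1OC
F4 | step 5 | 2-[2-(3,4-dimethoxyphenyl)-5,7-dimethoxy-4-oxo-4H-chromen-8-yl]-3,4-dimethoxybenzoic acid | COc1ccc(-c2cc(=O)c3c(OC)cc(OC)c(-c4c(OC)c(OC)ccc4C(=O)O)c3o2)cc1OC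
F5 | step 9 | lactone of 15 between the ring-D carboxyl group and the C7 oxygen | O=C1Oc2cc(O)c3c(=O)cc(-c4ccc(O)c(O)c4)oc3c2-c2c(O)c(O)ccc21
F6 | step 2 | tert-butyl 2-bromo-3,4-dimethoxybenzoate | COc1ccc(C(=O)OC(C)(C)C)c(Br)c1OC
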